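## Retrosynthetic overview

1. Target 25 ⇐ BCl3 removal of the 7-O-isopropyl and 4'-O-benzyl groups from 24 ⇐ methylation of the free 8-OH of hydroquinone 23.
2. Ring A (formed last): 23 ⇐ 4-hydroxy-4-(pyranon-3-yl)cyclobutenone 20 by thermal ring expansion, which makes the C8–C8a bond.
3. 20 ⇐ C5–C4a bond from pyranonylmagnesium 19 (from bromide 14) and isopropyl methyl squarate 18 (from squaric acid 15).
4. Ring C (formed first; ring B is bought in): 14 ⇐ Achmatowicz ring expansion of aryl(3,4-dibromofuryl)carbinol 9 and hydrolytic aromatisation. The furan 3-bromine supplies the oxidation level of the C4 carbonyl and the 4-bromine survives as the metalation handle. 9 ⇐ 3,4-dibromofuran 7 + aldehyde 6 (from 2,5-dimethoxybenzaldehyde 1).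
5. Feature used: in ring A the contiguous carbons C5, C6, C7 and C8 all carry oxygen, with C5–OH and C8–O para to each other and C6–OMe and C7–O between them. This C4O4 unit is a squarate grafted onto the C4a=C8a double bond of the ring C pyranone.

Key step: step 11

Remark on the chemistry: the target has no stereocentre. Compounds 9, 11, 20 and 22 are racemic or diastereomeric mixtures and are used as such, since their sp3 centres vanish on aromatisation. 2,5-Dimethoxybenzaldehyde, 3,4-dibromofuran and squaric acid are taken as commercial.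

## Route

Step 1
Reactants: 1 2,5-dimethoxybenzaldehyde
Product: 3 2,5-dimethoxyphenol, via 2,5-dimethoxyphenyl formate 2 (not isolated)
Conditions: mCPBA (1.3 equiv), CH2Cl2, 0 °C → rt; then K2CO3 (cat.), MeOH, rt
Reagents that add atoms: mCPBA (3-chloroperoxybenzoic acid), OOC(=O)c1cccc(Cl)c1
Why: Baeyer–Villiger oxidation, in which the electron-rich aryl group migrates in preference to hydride to give the aryl formate, which is then methanolysed to the phenol.

Step 2
Reactants: 3 2,5-dimethoxyphenol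
Product: 4 2-(benzyloxy)-1,4-dimethoxybenzene
Conditions: BnBr, K2CO3, DMF, rt
Reagents that add atoms: benzyl bromide, BrCc1ccccc1
Why: Williamson ether synthesis on the phenoxide, with no competing nucleophile in the molecule.

Step 3
Reactants: 4 2-(benzyloxy)-1,4-dimethoxybenzene
Product: 6 4-(benzyloxy)-2,5-dimethoxybenzaldehyde, via aryl iminium chloride 5 (not isolated)
Conditions: POCl3, DMF, 0 → 70 °C; then H2O
Reagents that add atoms: N,N-dimethylformamide, CN(C)C=O; water, O
Why: Vilsmeier–Haack formylation should occur at the ring position para to the benzyloxy group and ortho to a methoxy group, the most activated unhindered site (the pattern seen with 1,2,4-trialkoxybenzenes), and the iminium salt hydrolyses to the aldehyde.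

Step 4
Reactants: 7 3,4-dibromofuran; 6 4-(benzyloxy)-2,5-dimethoxybenzaldehyde
Product: 9 (RS)-[4-(benzyloxy)-2,5-dimethoxyphenyl](3,4-dibromofuran-2-yl)methanol, via 3,4-dibromo-2-furyllithium 8 (not isolated)
Conditions: LiN(iPr)2 (LDA), THF, −78 °C; then 6, −78 → −40 °C; aq. NH4Cl
Reagents that add atoms: none
Why: α-Deprotonation of the furan next to the ring oxygen and a bromine by the amide base at −78 °C (no bromine–lithium exchange or halogen migration expected at this temperature), followed by 1,2-addition to the aldehyde; the carbinol centre forms racemic and is destroyed in step 6.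

Step 5
Reactants: 9 (RS)-[4-(benzyloxy)-2,5-dimethoxyphenyl](3,4-dibromofuran-2-yl)methanol
Product: 11 2-[4-(benzyloxy)-2,5-dimethoxyphenyl]-4,5-dibromo-6-hydroxy-2H-pyran-3(6H)-one (mixture of diastereomers), via open-chain enedione 10 (not isolated)
Conditions: mCPBA (1.2 equiv), CH2Cl2, 0 °C → rt
Reagents that add atoms: mCPBA (3-chloroperoxybenzoic acid), OOC(=O)c1cccc(Cl)c1
Why: Achmatowicz rearrangement: oxygen transfer to the furan, opening to the cis-enedione and closure of the carbinol oxygen onto the aldehyde; a peracid is chosen because a bromonium source would attack the trialkoxyphenyl ring faster than the doubly brominated furan.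

Step 6
Reactants: 11 2-[4-(benzyloxy)-2,5-dimethoxyphenyl]-4,5-dibromo-6-hydroxy-2H-pyran-3(6H)-one
Product: 13 2-[4-(benzyloxy)-2,5-dimethoxyphenyl]-5-bromo-3-hydroxy-4H-pyran-4-one, via 3-hydroxypyrylium chloride 12 (not isolated)
Conditions: aq. HCl (1 M), 1,4-dioxane, 80 °C
Reagents that add atoms: water, O
Why: Acid-induced enolisation toward C2 and loss of the anomeric hydroxyl give a 3-hydroxypyrylium ion, water adds at C4 and the geminal bromohydrin expels HBr, so the former furan 3-bromine supplies the C4 carbonyl while the 5-bromine is untouched; this is the known hydrolytic conversion of 4-halo-6-hydroxy-2H-pyran-3(6H)-ones into 3-hydroxy-4-pyranones.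

Step 7
Reactants: 13 2-[4-(benzyloxy)-2,5-dimethoxyphenyl]-5-bromo-3-hydroxy-4H-pyran-4-one
Product: 14 2-[4-(benzyloxy)-2,5-dimethoxyphenyl]-5-bromo-3-methoxy-4H-pyran-4-one
Conditions: MeI, K2CO3, acetone, reflux
Reagents that add atoms: iodomethane, CI
Why: Williamson O-methylation of the acidic enolic 3-hydroxyl, the only acidic site.

Step 8
Reactants: 15 squaric acid (3,4-dihydroxycyclobut-3-ene-1,2-dione)
Product: 16 3,4-dichlorocyclobut-3-ene-1,2-dione
Conditions: (COCl)2 (2.2 equiv), DMF (cat.), toluene, 50 °C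
Reagents that add atoms: oxalyl chloride, O=C(Cl)C(Cl)=O
Why: Chlorodehydroxylation of the vinylogous acid by the chloroiminium species formed from oxalyl chloride and DMF, as for a carboxylic acid to acid chloride conversion.

Step 9
Reactants: 16 3,4-dichlorocyclobut-3-ene-1,2-dione
Product: 18 3-methoxy-4-(propan-2-yloxy)cyclobut-3-ene-1,2-dione, via 3-chloro-4-isopropoxycyclobutenedione 17 (not isolated)
Conditions: i-PrOH (1.0 equiv), CH2Cl2, 0 °C → rt; then MeOH, Et3N, −20 °C
Reagents that add atoms: propan-2-ol, CC(C)O; methanol, CO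
Why: Stepwise addition–elimination at the vinylogous acid chloride: the first alkoxy group deactivates the remaining chloride, so one equivalent of the hindered alcohol should stop at the ester chloride, and methanol with base then displaces the second chloride at low temperature without alkoxy scrambling.

Step 10
Reactants: 14 2-[4-(benzyloxy)-2,5-dimethoxyphenyl]-5-bromo-3-methoxy-4H-pyran-4-one; 18 3-methoxy-4-(propan-2-yloxy)cyclobut-3-ene-1,2-dione
Product: 20 (RS)-4-hydroxy-4-{6-[4-(benzyloxy)-2,5-dimethoxyphenyl]-5-methoxy-4-oxo-4H-pyran-3-yl}-3-methoxy-2-(propan-2-yloxy)cyclobut-2-en-1-one, via pyranonylmagnesium chloride 19 (not isolated)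
Conditions: i-PrMgCl·LiCl (1.05 equiv), THF, −40 °C; then added to 18 (1.3 equiv), THF, −78 °C; aq. NH4Cl
Reagents that add atoms: none
Why: Bromine–magnesium exchange on the electron-poor α-bromo vinylogous ester, then Grignard 1,2-addition (kept cold to avoid ring-opening β-elimination) to the squarate, which should prefer the carbonyl flanked by the methoxy-bearing carbon because the isopropoxy group shields the other; the minor regioisomeric adduct is removed by chromatography, and the racemic carbinol centre is lost in step 11.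

Step 11
Reactants: 20 (RS)-4-hydroxy-4-{6-[4-(benzyloxy)-2,5-dimethoxyphenyl]-5-methoxy-4-oxo-4H-pyran-3-yl}-3-methoxy-2-(propan-2-yloxy)cyclobut-2-en-1-one
Product: 23 2-[4-(benzyloxy)-2,5-dimethoxyphenyl]-5,8-dihydroxy-3,6-dimethoxy-7-(propan-2-yloxy)-4H-chromen-4-one, via dienylketene 21 (not isolated), via 8aH-chromenedione 22 (not isolated)
Conditions: degassed p-xylene, 135 °C, Ar
Reagents that add atoms: none
Why: Heating breaks the C1–C4 bond of the cyclobutenone by conrotatory four-electron electrocyclic opening to dienylketene 21, whose ketene C=C, enol C=C and pyranone C=C form a hexatriene that closes by thermal disrotatory six-electron electrocyclisation (ketene carbon to the pyranone CH, the future C8–C8a bond), and enolisation of the 8aH-dienone 22 aromatises ring A. The closest known reaction is the Moore rearrangement of 4-aryl- and 4-alkenyl-4-hydroxycyclobutenones to hydroquinones, the weakly aromatic pyranone double bond playing the alkenyl part. Ring A is closed by this 6π electrocyclisation, with C5 to C8 and their four oxygens all delivered by the squarate. No stereocentre remains, since the carbinol carbon of 20 becomes sp2 on ring opening and the transient C8a centre of 22 is lost on tautomerisation. The step needs torquoselectivity that puts the pyranonyl group inward, cis to the ketene, and the donor hydroxyl's strong preference for outward rotation secures it; the substituent pattern (6-OMe, 7-O-iPr, new hydroxyls at C5 and C8) is fixed by the connectivity of 20, and the pyranone CH is the only available terminus because the other neighbour of the attachment carbon is the C4 carbonyl.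

Step 12
Reactants: 23 2-[4-(benzyloxy)-2,5-dimethoxyphenyl]-5,8-dihydroxy-3,6-dimethoxy-7-(propan-2-yloxy)-4H-chromen-4-one
Product: 24 2-[4-(benzyloxy)-2,5-dimethoxyphenyl]-5-hydroxy-3,6,8-trimethoxy-7-(propan-2-yloxy)-4H-chromen-4-one
Conditions: MeI (1.2 equiv), K2CO3, degassed acetone, rt, Ar
Reagents that add atoms: iodomethane, CI
Why: Chemoselective Williamson methylation, since the 5-hydroxyl is locked in a hydrogen bond to the C4 carbonyl and is far less nucleophilic than the free 8-hydroxyl; exclusion of air prevents oxidation of the hydroquinone to the quinone.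

Step 13
Reactants: 24 2-[4-(benzyloxy)-2,5-dimethoxyphenyl]-5-hydroxy-3,6,8-trimethoxy-7-(propan-2-yloxy)-4H-chromen-4-one
Product: 25 5,7-dihydroxy-2-(4-hydroxy-2,5-dimethoxyphenyl)-3,6,8-trimethoxy-4H-chromen-4-one (5,7,4'-trihydroxy-3,6,8,2',5'-pentamethoxyflavone)
Conditions: BCl3, C6HMe5 (pentamethylbenzene), CH2Cl2, −78 → 0 °C; then MeOH/H2O
Reagents that add atoms: none
Why: Lewis acid dealkylation, in which BCl3 cleaves the secondary isopropyl ether and the benzyl ether much faster than aryl methyl ethers at or below 0 °C, pentamethylbenzene traps the benzyl cation, and the boron chelate between O5 and the C4 carbonyl keeps the reagent away from the 3-methoxy group.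

## Compound list

1 | 2,5-dimethoxybenzaldehyde | COc1ccc(OC)c(C=O)c1 | starting material
2 | 2,5-dimethoxyphenyl formate | COc1ccc(OC)c(OC=O)c1 | intermediate (not isolated)
3 | 2,5-dimethoxyphenol | COc1ccc(OC)c(O)c1 | intermediate
4 | 2-(benzyloxy)-1,4-dimethoxybenzene | COc1ccc(OC)c(OCc2ccccc2)c1 | intermediate
5 | N-[4-(benzyloxy)-2,5-dimethoxybenzylidene]-N-methylmethanaminium chloride | COc1cc(OCc2ccccc2)c(OC)cc1C=[N+](C)C.[Cl-] | intermediate (not isolated)
6 | 4-(benzyloxy)-2,5-dimethoxybenzaldehyde | COc1cc(OCc2ccccc2)c(OC)cc1C=O | intermediate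
7 | 3,4-dibromofuran | Brc1cocc1Br | starting material
8 | (3,4-dibromofuran-2-yl)lithium | [Li]c1occ(Br)c1Br | intermediate (not isolated)
9 | (RS)-[4-(benzyloxy)-2,5-dimethoxyphenyl](3,4-dibromofuran-2-yl)methanol (racemic) | COc1cc(OCc2ccccc2)c(OC)cc1C(O)c1occ(Br)c1Br | intermediate
10 | (Z)-5-[4-(benzyloxy)-2,5-dimethoxyphenyl]-2,3-dibromo-5-hydroxy-4-oxopent-2-enal (racemic) | COc1cc(OCc2ccccc2)c(OC)cc1C(O)C(=O)/C(Br)=C(Br)\C=O | intermediate (not isolated)
11 | 2-[4-(benzyloxy)-2,5-dimethoxyphenyl]-4,5-dibromo-6-hydroxy-2H-pyran-3(6H)-one (diastereomer mixture, racemic) | COc1cc(OCc2ccccc2)c(OC)cc1C1OC(O)C(Br)=C(Br)C1=O | intermediate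
12 | 2-[4-(benzyloxy)-2,5-dimethoxyphenyl]-4,5-dibromo-3-hydroxypyrylium chloride | COc1cc(OCc2ccccc2)c(OC)cc1-c1[o+]cc(Br)c(Br)c1O.[Cl-] | intermediate (not isolated)
13 | 2-[4-(benzyloxy)-2,5-dimethoxyphenyl]-5-bromo-3-hydroxy-4H-pyran-4-one | COc1cc(OCc2ccccc2)c(OC)cc1-c1occ(Br)c(=O)c1O | intermediate
14 | 2-[4-(benzyloxy)-2,5-dimethoxyphenyl]-5-bromo-3-methoxy-4H-pyran-4-one | COc1cc(OCc2ccccc2)c(OC)cc1-c1occ(Br)c(=O)c1OC | intermediate
15 | squaric acid | OC1=C(O)C(=O)C1=O | starting material
16 | 3,4-dichlorocyclobut-3-ene-1,2-dione | ClC1=C(Cl)C(=O)C1=O | intermediate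
17 | 3-chloro-4-(propan-2-yloxy)cyclobut-3-ene-1,2-dione | CC(C)OC1=C(Cl)C(=O)C1=O | intermediate (not isolated)
18 | 3-methoxy-4-(propan-2-yloxy)cyclobut-3-ene-1,2-dione | COC1=C(OC(C)C)C(=O)C1=O | intermediate
19 | {6-[4-(benzyloxy)-2,5-dimethoxyphenyl]-5-methoxy-4-oxo-4H-pyran-3-yl}magnesium chloride | COc1cc(OCc2ccccc2)c(OC)cc1-c1occ([Mg]Cl)c(=O)c1OC | intermediate (not isolated)
20 | (RS)-4-hydroxy-4-{6-[4-(benzyloxy)-2,5-dimethoxyphenyl]-5-methoxy-4-oxo-4H-pyran-3-yl}-3-methoxy-2-(propan-2-yloxy)cyclobut-2-en-1-one (racemic) | COc1cc(OCc2ccccc2)c(OC)cc1-c1occ(C2(O)C(OC)=C(OC(C)C)C2=O)c(=O)c1OC | intermediate (key-step precursor)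
21 | 4-hydroxy-3-methoxy-2-(propan-2-yloxy)-4-{6-[4-(benzyloxy)-2,5-dimethoxyphenyl]-5-methoxy-4-oxo-4H-pyran-3-yl}buta-1,3-dien-1-one, pyranonyl cis to the ketene-bearing carbon | COc1cc(OCc2ccccc2)c(OC)cc1-c1occ(/C(O)=C(OC)\C(OC(C)C)=C=O)c(=O)c1OC | intermediate (not isolated)
22 | 2-[4-(benzyloxy)-2,5-dimethoxyphenyl]-5-hydroxy-3,6-dimethoxy-7-(propan-2-yloxy)-8aH-chromene-4,8-dione (racemic) | COC1=C(c2cc(OC)c(OCc3ccccc3)cc2OC)OC2C(=O)C(OC(C)C)=C(OC)C(O)=C2C1=O | intermediate (not isolated)
23 | 2-[4-(benzyloxy)-2,5-dimethoxyphenyl]-5,8-dihydroxy-3,6-dimethoxy-7-(propan-2-yloxy)-4H-chromen-4-one | COc1c(O)c2c(=O)c(OC)c(-c3cc(OC)c(OCc4ccccc4)cc3OC)oc2c(O)c1OC(C)C | intermediate (key-step product)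
24 | 2-[4-(benzyloxy)-2,5-dimethoxyphenyl]-5-hydroxy-3,6,8-trimethoxy-7-(propan-2-yloxy)-4H-chromen-4-one | COc1c(O)c2c(=O)c(OC)c(-c3cc(OC)c(OCc4ccccc4)cc3OC)oc2c(OC)c1OC(C)C | intermediate
25 | 5,7,4'-trihydroxy-3,6,8,2',5'-pentamethoxyflavone | COc1cc(-c2oc3c(OC)c(O)c(OC)c(O)c3c(=O)c2OC)c(OC)cc1O | target

## Step count and main risks

Total: 13 steps. Longest linear sequence: 11 steps (steps 1–7, then 10–13); steps 8–9 form the squarate branch.

**Step 11.** The ring expansion may be diverted by inward rotation of the hydroxyl, by addition of the enol O–H to the ketene (lactone formation), or by air oxidation of the electron-rich hydroquinone during isolation. The fallback masks the carbinol and bypasses the free hydroquinone. It sets out from 20, which is silylated (TBSOTf, 2,6-lutidine, CH2Cl2, −78 °C) to the tert-butyldimethylsilyl ether of the cyclobutenone F1. Thermolysis in p-xylene should then give the 8-hydroxy-5-silyloxyflavone F2, the bulky silyloxy group reinforcing outward rotation and removing the O–H. Methylation (MeI, K2CO3, acetone) gives the 8-methoxy-5-silyloxyflavone F3, and Bu4NF in THF frees the 5-hydroxyl, returning to the route at 24.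

**Step 10.** The two squarate carbonyls may be discriminated poorly, so that the wanted adduct is not the main product, and the magnesiated pyranone may be lost by ring opening. The fallback removes the regiochemical question. It sets out from 14, which after the same exchange is added to commercial diisopropyl squarate to give the symmetrical diisopropoxy adduct F4. Thermolysis gives the 5,8-dihydroxy-6,7-diisopropoxyflavone F5, and MeI/K2CO3 gives the 8-methyl ether F6. BCl3 with pentamethylbenzene removes both isopropyl groups and the benzyl group to give the 5,6,7,4'-tetrahydroxyflavone F7. Benzyl bromide (2 equiv) and K2CO3 in DMF should alkylate the two most acidic hydroxyls to give the 7,4'-dibenzyl ether F8. MeI/K2CO3 then methylates the 6-hydroxyl while the chelated 5-hydroxyl stays free, giving the 6-methyl ether F9. Hydrogenolysis (H2, Pd/C, EtOAc) returns to the route at the target 25.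

**Step 5.** The peracid may be consumed by the electron-rich ring B, or oxygen transfer to the deactivated dibromofuran may be too slow. The fallback builds ring C before ring B is attached. It sets out from 7 and from 4 and returns at 14.
- From 7, LDA and then paraformaldehyde give (3,4-dibromofuran-2-yl)methanol F10.
- With no arene present, N-bromosuccinimide in aqueous THF (NaHCO3) should give 4,5-dibromo-6-hydroxy-2H-pyran-3(6H)-one F11.
- Hot aqueous acid gives 5-bromo-3-hydroxy-4H-pyran-4-one F12.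
- N-Iodosuccinimide iodinates the position ortho to the enolic hydroxyl to give 5-bromo-3-hydroxy-2-iodo-4H-pyran-4-one F13.
- MeI/K2CO3 gives 5-bromo-2-iodo-3-methoxy-4H-pyran-4-one F14.
- From 4, N-bromosuccinimide in MeCN gives 1-(benzyloxy)-4-bromo-2,5-dimethoxybenzene F15.
- n-BuLi, then B(OiPr)3 and acidic work-up give [4-(benzyloxy)-2,5-dimethoxyphenyl]boronic acid F16.
- Suzuki–Miyaura coupling of F14 with F16 (Pd(PPh3)4, K2CO3, dioxane/H2O, 60 °C) should occur at the carbon–iodine bond only and gives 14.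

## Further compounds

F1 | step 11 | (RS)-4-[(tert-butyldimethylsilyl)oxy]-4-{6-[4-(benzyloxy)-2,5-dimethoxyphenyl]-5-methoxy-4-oxo-4H-pyran-3-yl}-3-methoxy-2-(propan-2-yloxy)cyclobut-2-en-1-one | COc1cc(OCc2ccccc2)c(OC)cc1-c1occ(C2(O[Si](C)(C)C(C)(C)C)C(OC)=C(OC(C)C)C2=O)c(=O)c1OC
F2 | step 11 | 2-[4-(benzyloxy)-2,5-dimethoxyphenyl]-5-[(tert-butyldimethylsilyl)oxy]-8-hydroxy-3,6-dimethoxy-7-(propan-2-yloxy)-4H-chromen-4-one | COc1c(O[Si](C)(C)C(C)(C)C)c2c(=O)c(OC)c(-c3cc(OC)c(OCc4ccccc4)cc3OC)oc2c(O)c1OC(C)C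
F3 | step 11 | 2-[4-(benzyloxy)-2,5-dimethoxyphenyl]-5-[(tert-butyldimethylsilyl)oxy]-3,6,8-trimethoxy-7-(propan-2-yloxy)-4H-chromen-4-one | COc1c(O[Si](C)(C)C(C)(C)C)c2c(=O)c(OC)c(-c3cc(OC)c(OCc4ccccc4)cc3OC)oc2c(OC)c1OC(C)C
F4 | step 10 | (RS)-4-hydroxy-4-{6-[4-(benzyloxy)-2,5-dimethoxyphenyl]-5-methoxy-4-oxo-4H-pyran-3-yl}-2,3-bis(propan-2-yloxy)cyclobut-2-en-1-one | COc1cc(OCc2ccccc2)c(OC)cc1-c1occ(C2(O)C(OC(C)C)=C(OC(C)C)C2=O)c(=O)c1OC
F5 | step 10 | 2-[4-(benzyloxy)-2,5-dimethoxyphenyl]-5,8-dihydroxy-3-methoxy-6,7-bis(propan-2-yloxy)-4H-chromen-4-one | CC(C)Oc1c(O)c2c(=O)c(OC)c(-c3cc(OC)c(OCc4ccccc4)cc3OC)oc2c(O)c1OC(C)C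
F6 | step 10 | 2-[4-(benzyloxy)-2,5-dimethoxyphenyl]-5-hydroxy-3,8-dimethoxy-6,7-bis(propan-2-yloxy)-4H-chromen-4-one | CC(C)Oc1c(O)c2c(=O)c(OC)c(-c3cc(OC)c(OCc4ccccc4)cc3OC)oc2c(OC)c1OC(C)C
F7 | step 10 | 5,6,7-trihydroxy-2-(4-hydroxy-2,5-dimethoxyphenyl)-3,8-dimethoxy-4H-chromen-4-one | COc1cc(-c2oc3c(OC)c(O)c(O)c(O)c3c(=O)c2OC)c(OC)cc1O
F8 | step 10 | 7-(benzyloxy)-2-[4-(benzyloxy)-2,5-dimethoxyphenyl]-5,6-dihydroxy-3,8-dimethoxy-4H-chromen-4-one | COc1cc(-c2oc3c(OC)c(OCc4ccccc4)c(O)c(O)c3c(=O)c2OC)c(OC)cc1OCc1ccccc1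
F9 | step 10 | 7-(benzyloxy)-2-[4-(benzyloxy)-2,5-dimethoxyphenyl]-5-hydroxy-3,6,8-trimethoxy-4H-chromen-4-one | COc1cc(-c2oc3c(OC)c(OCc4ccccc4)c(OC)c(O)c3c(=O)c2OC)c(OC)cc1OCc1ccccc1
F10 | step 5 | (3,4-dibromofuran-2-yl)methanol | OCc1occ(Br)c1Br
F11 | step 5 | 4,5-dibromo-6-hydroxy-2H-pyran-3(6H)-one (racemic) | OC1OCC(=O)C(Br)=C1Br
F12 | step 5 | 5-bromo-3-hydroxy-4H-pyran-4-one | O=c1c(O)cocc1Br
F13 | step 5 | 5-bromo-3-hydroxy-2-iodo-4H-pyran-4-one | O=c1c(O)c(I)occ1Br
F14 | step 5 | 5-bromo-2-iodo-3-methoxy-4H-pyran-4-one | COc1c(I)occ(Br)c1=O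
F15 | step 5 | 1-(benzyloxy)-4-bromo-2,5-dimethoxybenzene | COc1cc(OCc2ccccc2)c(OC)cc1Br
F16 | step 5 | [4-(benzyloxy)-2,5-dimethoxyphenyl]boronic acid | COc1cc(OCc2ccccc2)c(OC)cc1B(O)O
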